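The six ring carbons are numbered C1 (alkylidene carbon), C2 and C3 (CH2), C4 (carbinol), C5 (quaternary) and C6 (CH). The route rests on forming the ring bond C1–C2, as C1=C2, by ring-rearrangement enyne metathesis, which exploits the unsubstituted C2–C3 edge beside C1 and the two-carbon stub on C5. The precursor is a cyclopentene (C2, C3, C4, C5 and the future vinyl carbon) bearing the C6–C1 alkyne arm on C5. One operation opens the five-membered ring, closes the six-membered one, and delivers a 1,3-diene for cis-1,4-hydrogenation to the tetrasubstituted olefin plus the C5 vinyl group for the side chain. The cyclopentene, first cis-fused to a lactone, is a temporary scaffold relaying C5 to C4 and C6.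

Key step: step 11

Assumption: (S)-TRIP is taken as the phosphoric acid antipode that gives Si-face propargylation in step 14 (if the sense is the opposite, (R)-TRIP is used), and but-1-en-3-yne (19) is bought as a solution.

Step 1
Reactants: 1 2-methylcyclopentane-1,3-dione; 2 tert-butyl bromoacetate
Product: 3 tert-butyl 2-(1-methyl-2,5-dioxocyclopentyl)acetate
Conditions: KOt-Bu, DMSO, rt
Reagents that add atoms: none
Why: C-alkylation of the 1,3-dione enolate by the soft α-halo ester (enolate alkylation) should give the achiral dione whose quaternary carbon becomes C5.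

Step 2
Reactants: 3 dione ester
Product: 4 hydroxy ketone (1R,2R) with OH cis to the acetate arm
Conditions: (S)-Me-CBS oxazaborolidine (20 mol %), catecholborane, toluene, −78 °C
Reagents that add atoms: none
Why: CBS desymmetrising reduction: hydride is delivered anti to the acetate arm to the one enantiotopic carbonyl that the (S)-catalyst reduces to the (R)-carbinol, which fixes the absolute configuration of the quaternary carbon (future C5).

Step 3
Reactants: 4 hydroxy ketone
Product: 5 exo-methylene alcohol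
Conditions: Tebbe reagent Cp2Ti(μ-Cl)(μ-CH2)AlMe2, pyridine (cat.), THF/toluene, −40 → 0 °C
Reagents that add atoms: Tebbe reagent, C[Al-]1(C)C[Ti](C2C=CC=C2)(C2C=CC=C2)[Cl+]1
Why: Tebbe methylenation is non-basic, so the β-hydroxy ketone should not open by retro-aldol and the hindered tert-butyl ester is left alone; no stereocentre changes.

Step 4
Reactants: 5 exo-methylene alcohol
Product: 6 skipped diene ester
Conditions: Burgess reagent, benzene, 50 °C
Reagents that add atoms: none
Why: Burgess syn-elimination of the secondary alcohol can only run toward the ring CH2 (the other neighbour is quaternary) and should give the cyclopentene C=C that is opened later.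

Step 5
Reactants: 6 skipped diene ester
Product: 7 cis-fused iodolactone
Conditions: I2, NaHCO3, MeCN, 0 °C → rt, dark
Reagents that add atoms: iodine, II
Why: Iodolactonisation with the tert-butyl ester as nucleophile (loss of isobutene): the more nucleophilic 1,1-disubstituted olefin reacts at its tertiary carbon, and a five–five ring fusion can only be cis, so the new C–O bond (future C4–OH) is set syn to the acetate arm on C5.

Step 6
Reactants: 7 iodolactone
Product: 8 cis-fused dimethyl lactone
Conditions: Bu3SnH, AIBN (cat.), benzene, 80 °C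
Reagents that add atoms: none
Why: Radical deiodination with tin hydride turns CH2I into the C4 methyl; the primary β-acyloxy radical should be reduced faster than it can rearrange.

Step 7
Reactants: 8 dimethyl lactone; 9 tert-butyl(3-iodopropoxy)dimethylsilane
Product: 11 α-alkylated lactone (3S,3aS,6aS), via lithium enolate 10 (not isolated)
Conditions: LDA (LiN(i-Pr)2), THF, −78 °C; then 9, DMPU, −78 → −20 °C
Reagents that add atoms: none
Why: Lactone enolate alkylation: the primary iodide should approach the enolate of the cis-fused bicycle from the convex face, which places the chain cis to both angular methyls and sets C6.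

Step 8
Reactants: 11 alkylated lactone
Product: 12 lactol (anomeric mixture)
Conditions: DIBAL-H (i-Bu2AlH), CH2Cl2, −78 °C
Reagents that add atoms: none
Why: Partial reduction of the lactone stops at the tetrahedral aluminate at low temperature and should give the lactol without touching any other stereocentre.

Step 9
Reactants: 12 lactol
Product: 13 terminal alkyne with free tertiary alcohol
Conditions: dimethyl (1-diazo-2-oxopropyl)phosphonate, K2CO3, MeOH, 0 °C → rt
Reagents that add atoms: Ohira–Bestmann reagent, CC(=O)C(=[N+]=[N-])P(=O)(OC)OC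
Why: Seyferth–Gilbert homologation with the Ohira–Bestmann reagent acts on the open hydroxy-aldehyde form of the lactol and should give the alkyne (C1) while releasing the C4 alcohol; the hindered C6 centre is not expected to epimerise under these mild conditions.

Step 10
Reactants: 13 terminal alkyne
Product: 16 propargylic silyl ether, via dilithium acetylide alkoxide 14 (not isolated), via dilithium propargylic alkoxide 15 (not isolated)
Conditions: n-BuLi (2.2 equiv), THF, −78 → 0 °C; (CH2O)n; then TBSCl, 0 °C → rt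
Reagents that add atoms: paraformaldehyde (as formaldehyde), C=O; TBSCl, CC(C)(C)[Si](C)(C)Cl
Why: Acetylide addition to formaldehyde followed by O-silylation, which should be selective for the primary propargylic alkoxide over the hindered tertiary one.

Step 11
Reactants: 16 cyclopentene-yne
Product: 17 cyclohexene 1,3-diene with C5 vinyl group
Conditions: second-generation Grubbs catalyst RuCl2(=CHPh)(H2IMes)(PCy3) (10 mol %), ethylene (1 atm), toluene (0.01 M), 80 °C
Reagents that add atoms: ethylene, C=C
Why: Ring-opening/ring-closing enyne metathesis: the ruthenium methylidene formed with ethylene opens the cyclopentene with Ru on the less hindered olefinic carbon (C2) and CH2 on the neopentylic one, the C2 alkylidene then adds to the alkyne at C1 in the exo mode of a 1,7-enyne to close the six-membered ring through the new C1=C2 bond, and ethylene releases the resulting vinyl carbene as the 1,1-disubstituted olefin. The closest known reaction type is the ethylene-promoted ring-opening/ring-closing metathesis of cycloalkene-ynes. No stereocentre is formed, and C4, C5 and C6 are carried through unchanged. The selectivity needed is closure of the six-membered ring over the alternatives: closure at the proximal olefinic carbon would need a cyclobutene and is not viable, and the irreversible, strongly exothermic enyne step should drain the reversible cyclopentene opening. Ethylene also suppresses oligomerisation and regenerates the methylidene, and the free tertiary alcohol and silyl ethers should be tolerated.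

Step 12
Reactants: 17 1,3-diene
Product: 18 tetrasubstituted (Z)-alkylidene cyclohexanol
Conditions: Cr(CO)3(η6-C10H8) (naphthalene complex, 20 mol %), H2 (50 atm), THF, 45 °C
Reagents that add atoms: none
Why: Arene–Cr(CO)3-catalysed 1,4-hydrogenation adds H2 only to the termini of an η4-s-cis diene, so the new exocyclic double bond at C1 should carry the new methyl cis to C2 (Z), and the isolated vinyl group should not be reduced.

Step 13
Reactants: 19 but-1-en-3-yne
Product: 21 (1E)-1-iodo-2-methylbuta-1,3-diene, via dienylalane 20 (not isolated)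
Conditions: Me3Al, Cp2ZrCl2 (25 mol %), CH2Cl2, 0 °C → rt; then I2, THF, −30 °C
Reagents that add atoms: trimethylaluminium, C[Al](C)C; iodine, II
Why: Zr-catalysed syn-carboalumination of the terminal alkyne (Negishi) and iodinolysis with retention should give the (E)-iodo diene.

Step 14
Reactants: 22 3-methylbut-2-enal; 23 allenylboronic acid pinacol ester
Product: 24 (4S)-6-methylhept-5-en-1-yn-4-ol
Conditions: (S)-TRIP (10 mol %), 4 Å MS, toluene, −20 °C
Reagents that add atoms: none
Why: Chiral phosphoric acid-catalysed propargylboration through a six-membered cyclic SE2′ transition state; the catalyst shields the Re face of the aldehyde so that Si-face addition sets the (S)-carbinol.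

Step 15
Reactants: 24 homopropargylic alcohol
Product: 26 (1E,4S)-1-iodo-2,6-dimethylhepta-1,5-dien-4-ol, via alkenylalane 25 (not isolated)
Conditions: Me3Al (3 equiv), Cp2ZrCl2 (20 mol %), H2O (1 equiv), CH2Cl2, −20 °C; then I2, THF, −30 °C
Reagents that add atoms: trimethylaluminium, C[Al](C)C; iodine, II
Why: Zr-catalysed syn-methylalumination of the alkyne (hydroxyl carried as its aluminium alkoxide) and iodinolysis with retention should give the (E)-trisubstituted vinyl iodide; the water-accelerated low-temperature variant limits ionisation of the allylic alkoxide.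

Step 16
Reactants: 26 iodo dienol
Product: 27 threo epoxy alcohol vinyl iodide
Conditions: mCPBA, CH2Cl2, −20 → 0 °C
Reagents that add atoms: mCPBA, OOC(=O)c1cccc(Cl)c1
Why: Hydroxyl-directed peracid epoxidation of the allylic alcohol in its A(1,3)-minimised conformer (cis-methyl on the olefin) should give the threo epoxy alcohol, that is the (R)-epoxide carbon next to the (S)-carbinol; the iodoalkene is too electron-poor to react.

Step 17
Reactants: 18 vinyl cyclohexanol; 21 iodo diene
Product: 29 ring with (E)-dienyl chain, via B-alkyl-9-BBN 28 (not isolated)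
Conditions: 9-BBN, THF, rt → 60 °C; then aq. Cs2CO3, 21, PdCl2(dppf) (5 mol %), AsPh3, DMF, rt
Reagents that add atoms: none
Why: Anti-Markovnikov hydroboration of the only monosubstituted olefin and B-alkyl Suzuki–Miyaura coupling with retention of the vinyl iodide geometry should give the (E)-trisubstituted olefin.

Step 18
Reactants: 29 terminal diene; 27 epoxy vinyl iodide
Product: 31 complete skeleton as bis-silyl ether, via B-alkyl-9-BBN 30 (not isolated)
Conditions: 9-BBN, THF, 0 °C → rt; then aq. Cs2CO3, 27, PdCl2(dppf) (5 mol %), AsPh3, DMF, rt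
Reagents that add atoms: none
Why: 9-BBN should add only to the terminal CH=CH2 of the diene (the tri- and tetrasubstituted olefins are too hindered), and B-alkyl Suzuki–Miyaura coupling joins it to the vinyl iodide with retention; the epoxide and free alcohols tolerate the mild aqueous base.

Step 19
Reactants: 31 bis-silyl ether
Product: 32 tetraol
Conditions: TBAF (Bu4NF), AcOH, THF, 0 °C → rt
Reagents that add atoms: none
Why: Fluoride-mediated cleavage of the two primary TBS ethers, buffered with acetic acid so that the epoxy alcohol is neither opened nor rearranged.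

Step 20
Reactants: 32 tetraol
Product: 33 target CNP0161066.1
Conditions: MnO2 (activated), CH2Cl2, rt
Reagents that add atoms: none
Why: MnO2 should oxidise only the allylic primary alcohol to the enal and leave the saturated primary, secondary and tertiary alcohols and the olefin geometry untouched.

Compound list

1 | 2-methylcyclopentane-1,3-dione | CC1C(=O)CCC1=O | starting material
2 | tert-butyl bromoacetate | BrCC(=O)OC(C)(C)C | starting material
3 | tert-butyl 2-(1-methyl-2,5-dioxocyclopentyl)acetate | CC1(CC(=O)OC(C)(C)C)C(=O)CCC1=O | intermediate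
4 | tert-butyl 2-[(1R,2R)-2-hydroxy-1-methyl-5-oxocyclopentyl]acetate (OH cis to the acetate arm) | O=C1CC[C@@H](O)[C@@]1(C)CC(=O)OC(C)(C)C | intermediate
5 | tert-butyl 2-[(1S,2R)-2-hydroxy-1-methyl-5-methylidenecyclopentyl]acetate | C=C1CC[C@@H](O)[C@@]1(C)CC(=O)OC(C)(C)C | intermediate
6 | tert-butyl 2-[(1R)-1-methyl-5-methylidenecyclopent-2-en-1-yl]acetate | C=C1CC=C[C@@]1(C)CC(=O)OC(C)(C)C | intermediate
7 | (3aR,6aS)-6a-(iodomethyl)-3a-methyl-3,3a,6,6a-tetrahydro-2H-cyclopenta[b]furan-2-one | O=C1C[C@]2(C)C=CC[C@]2(CI)O1 | intermediate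
8 | (3aR,6aS)-3a,6a-dimethyl-3,3a,6,6a-tetrahydro-2H-cyclopenta[b]furan-2-one | O=C1C[C@]2(C)C=CC[C@]2(C)O1 | intermediate
9 | tert-butyl(3-iodopropoxy)dimethylsilane | CC(C)(C)[Si](C)(C)OCCCI | starting material
10 | lithium enolate of 8 | [Li]OC1=C[C@]2(C)C=CC[C@]2(C)O1 | intermediate
11 | (3S,3aS,6aS)-3-{3-[(tert-butyldimethylsilyl)oxy]propyl}-3a,6a-dimethyl-3,3a,6,6a-tetrahydro-2H-cyclopenta[b]furan-2-one (chain cis to both angular methyls) | O=C1[C@@H](CCCO[Si](C)(C)C(C)(C)C)[C@]2(C)C=CC[C@]2(C)O1 | intermediate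
12 | (3S,3aS,6aS)-3-{3-[(tert-butyldimethylsilyl)oxy]propyl}-3a,6a-dimethyl-3,3a,6,6a-tetrahydro-2H-cyclopenta[b]furan-2-ol (both anomers) | OC1[C@@H](CCCO[Si](C)(C)C(C)(C)C)[C@]2(C)C=CC[C@]2(C)O1 | intermediate
13 | (1S,2S)-2-[(3R)-6-[(tert-butyldimethylsilyl)oxy]hex-1-yn-3-yl]-1,2-dimethylcyclopent-3-en-1-ol | C#C[C@@H](CCCO[Si](C)(C)C(C)(C)C)[C@]1(C)C=CC[C@]1(C)O | intermediate
14 | dilithium salt of 13 (lithium acetylide and lithium tertiary alkoxide) | [Li]C#C[C@@H](CCCO[Si](C)(C)C(C)(C)C)[C@]1(C)C=CC[C@]1(C)O[Li] | intermediate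
15 | dilithium dialkoxide of the propargylic alcohol from 14 and formaldehyde | [Li]OCC#C[C@@H](CCCO[Si](C)(C)C(C)(C)C)[C@]1(C)C=CC[C@]1(C)O[Li] | intermediate
16 | (1S,2S)-2-[(4R)-1,7-bis[(tert-butyldimethylsilyl)oxy]hept-2-yn-4-yl]-1,2-dimethylcyclopent-3-en-1-ol | CC(C)(C)[Si](C)(C)OCC#C[C@@H](CCCO[Si](C)(C)C(C)(C)C)[C@]1(C)C=CC[C@]1(C)O | intermediate
17 | (1S,2S,3R)-2-ethenyl-1,2-dimethyl-4-{3-[(tert-butyldimethylsilyl)oxy]prop-1-en-2-yl}-3-{3-[(tert-butyldimethylsilyl)oxy]propyl}cyclohex-4-en-1-ol | C=C(CO[Si](C)(C)C(C)(C)C)C1=CC[C@](C)(O)[C@@](C)(C=C)[C@@H]1CCCO[Si](C)(C)C(C)(C)C | intermediate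
18 | (1S,2S,3R,4Z)-2-ethenyl-1,2-dimethyl-4-{1-[(tert-butyldimethylsilyl)oxy]propan-2-ylidene}-3-{3-[(tert-butyldimethylsilyl)oxy]propyl}cyclohexan-1-ol | C/C(CO[Si](C)(C)C(C)(C)C)=C1\CC[C@](C)(O)[C@@](C)(C=C)[C@@H]1CCCO[Si](C)(C)C(C)(C)C | intermediate
19 | but-1-en-3-yne | C#CC=C | starting material
20 | dimethyl[(1E)-2-methylbuta-1,3-dien-1-yl]alane | C[Al](C)/C=C(\C)C=C | intermediate
21 | (1E)-1-iodo-2-methylbuta-1,3-diene | I/C=C(\C)C=C | intermediate
22 | 3-methylbut-2-enal | CC(C)=CC=O | starting material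
23 | 4,4,5,5-tetramethyl-2-(propa-1,2-dien-1-yl)-1,3,2-dioxaborolane | C=C=CB1OC(C)(C)C(C)(C)O1 | starting material
24 | (4S)-6-methylhept-5-en-1-yn-4-ol | C#CC[C@H](O)C=C(C)C | intermediate
25 | (E)-alkenyl(dimethyl)alane of 24 with the hydroxyl as its dimethylaluminium alkoxide | C[Al](C)/C=C(\C)C[C@H](O[Al](C)C)C=C(C)C | intermediate
26 | (1E,4S)-1-iodo-2,6-dimethylhepta-1,5-dien-4-ol | I/C=C(\C)C[C@H](O)C=C(C)C | intermediate
27 | (1S,3E)-1-[(2R)-3,3-dimethyloxiran-2-yl]-4-iodo-3-methylbut-3-en-1-ol | I/C=C(\C)C[C@H](O)[C@H]1OC1(C)C | intermediate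
28 | B-alkyl-9-BBN from 18 (boron on the terminal carbon of the former vinyl group) | C/C(CO[Si](C)(C)C(C)(C)C)=C1\CC[C@](C)(O)[C@@](C)(CCB2C3CCCC2CCC3)[C@@H]1CCCO[Si](C)(C)C(C)(C)C | intermediate
29 | (1S,2S,3R,4Z)-1,2-dimethyl-2-[(3E)-4-methylhexa-3,5-dien-1-yl]-4-{1-[(tert-butyldimethylsilyl)oxy]propan-2-ylidene}-3-{3-[(tert-butyldimethylsilyl)oxy]propyl}cyclohexan-1-ol | C/C(CO[Si](C)(C)C(C)(C)C)=C1\CC[C@](C)(O)[C@@](C)(CC/C=C(\C)C=C)[C@@H]1CCCO[Si](C)(C)C(C)(C)C | intermediate
30 | B-alkyl-9-BBN from 29 (boron on the terminal carbon of the former diene) | C/C(CO[Si](C)(C)C(C)(C)C)=C1\CC[C@](C)(O)[C@@](C)(CC/C=C(\C)CCB2C3CCCC2CCC3)[C@@H]1CCCO[Si](C)(C)C(C)(C)C | intermediate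
31 | (1S,2S,3R,4Z)-2-[(3E,7E,10S)-10-[(2R)-3,3-dimethyloxiran-2-yl]-10-hydroxy-4,8-dimethyldeca-3,7-dien-1-yl]-1,2-dimethyl-4-{1-[(tert-butyldimethylsilyl)oxy]propan-2-ylidene}-3-{3-[(tert-butyldimethylsilyl)oxy]propyl}cyclohexan-1-ol | C/C(CO[Si](C)(C)C(C)(C)C)=C1\CC[C@](C)(O)[C@@](C)(CC/C=C(\C)CC/C=C(\C)C[C@H](O)[C@H]2OC2(C)C)[C@@H]1CCCO[Si](C)(C)C(C)(C)C | intermediate
32 | (1S,2S,3R,4Z)-2-[(3E,7E,10S)-10-[(2R)-3,3-dimethyloxiran-2-yl]-10-hydroxy-4,8-dimethyldeca-3,7-dien-1-yl]-4-(1-hydroxypropan-2-ylidene)-3-(3-hydroxypropyl)-1,2-dimethylcyclohexan-1-ol | C/C(CO)=C1\CC[C@](C)(O)[C@@](C)(CC/C=C(\C)CC/C=C(\C)C[C@H](O)[C@H]2OC2(C)C)[C@@H]1CCCO | intermediate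
33 | (2Z)-2-[(2R,3S,4S)-3-[(3E,7E,10S)-10-[(2R)-3,3-dimethyloxiran-2-yl]-10-hydroxy-4,8-dimethyldeca-3,7-dien-1-yl]-4-hydroxy-2-(3-hydroxypropyl)-3,4-dimethylcyclohexylidene]propanal (CNP0161066.1) | C/C(C=O)=C1\CC[C@](C)(O)[C@@](C)(CC/C=C(\C)CC/C=C(\C)C[C@H](O)[C@H]2OC2(C)C)[C@@H]1CCCO | target

Step count and risks

Total step count: 20. Longest linear sequence: 16 steps (steps 1–12 and 17–20).

Steps most likely to fail:

1. Step 11 (ring-rearrangement metathesis). The nearly strain-free cyclopentene, flanked by a quaternary carbon, may not be opened productively, so that only ethylene–alkyne cross-metathesis or oligomerisation takes place. The fallback sets out from 16 and comes back at 17, and opens the five-membered ring oxidatively instead. OsO4 (cat.)/NMO followed by NaIO4 should cleave the ring olefin to the dialdehyde (3S,4S,5R)-8-[(tert-butyldimethylsilyl)oxy]-5-{3-[(tert-butyldimethylsilyl)oxy]propyl}-4-formyl-3-hydroxy-3,4-dimethyloct-6-ynal F1. Ph3P=CH2 (1 equiv, THF, −78 °C) should methylenate only the unhindered CH2CHO group and give the 1,7-enyne aldehyde (2S,3R)-6-[(tert-butyldimethylsilyl)oxy]-3-{3-[(tert-butyldimethylsilyl)oxy]propyl}-2-[(2S)-2-hydroxypent-4-en-2-yl]-2-methylhex-4-ynal F2. Ordinary ring-closing enyne metathesis (second-generation Grubbs catalyst, CH2Cl2, 40 °C) then forms the same C1=C2 bond and gives the diene aldehyde (1S,2S,6R)-2-hydroxy-1,2-dimethyl-5-{3-[(tert-butyldimethylsilyl)oxy]prop-1-en-2-yl}-6-{3-[(tert-butyldimethylsilyl)oxy]propyl}cyclohex-4-ene-1-carbaldehyde F3. Methylenation of its neopentylic aldehyde (excess Ph3P=CH2, THF, reflux) gives 17.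

2. Step 12 (1,4-hydrogenation). The 2,3-disubstituted diene, with the bulky silyloxymethyl group on the exocyclic carbon, may fail to reach the planar s-cis η4 arrangement on chromium, so that the catalyst does not turn over. The fallback sets out from 13 and comes back at 18, and moves the reduction to a smaller, ester-activated diene of the class (dienoates) for which this hydrogenation is best established. 13 is C-acylated (n-BuLi 2.1 equiv, ClCO2Me, THF, −78 °C) to the ynoate methyl (4R)-7-[(tert-butyldimethylsilyl)oxy]-4-[(1S,5S)-5-hydroxy-1,5-dimethylcyclopent-2-en-1-yl]hept-2-ynoate F4. The ethylene-mediated ring-rearrangement metathesis of step 11 should give the cross-conjugated dienoate methyl 2-[(4S,5S,6R)-5-ethenyl-4-hydroxy-4,5-dimethyl-6-{3-[(tert-butyldimethylsilyl)oxy]propyl}cyclohex-1-en-1-yl]prop-2-enoate F5. Cr(CO)3(η6-C10H8)/H2 should then give, by the same cis-1,4-addition, the enoate methyl (2Z)-2-[(2R,3S,4S)-3-ethenyl-4-hydroxy-3,4-dimethyl-2-{3-[(tert-butyldimethylsilyl)oxy]propyl}cyclohexylidene]propanoate F6. DIBAL-H (i-Bu2AlH, CH2Cl2, −78 °C) reduces it to the allylic alcohol (1S,2S,3R,4Z)-2-ethenyl-4-(1-hydroxypropan-2-ylidene)-1,2-dimethyl-3-{3-[(tert-butyldimethylsilyl)oxy]propyl}cyclohexan-1-ol F7, and TBSCl/imidazole (DMF, 0 °C) returns 18.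

3. Step 7 (lactone alkylation). The angular methyl next to the enolate carbon may direct the electrophile to the concave face, giving poor or reversed facial selectivity at C6. The fallback sets out from 8 and comes back at 11, and makes C–H rather than C–C bond formation the stereo-determining event. If alkylation under the step 7 conditions delivers mainly the C6 epimer (3R,3aS,6aS)-3-{3-[(tert-butyldimethylsilyl)oxy]propyl}-3a,6a-dimethyl-3,3a,6,6a-tetrahydro-2H-cyclopenta[b]furan-2-one F8, this is deprotonated again (LiN(i-Pr)2, THF, −78 → 0 °C) and the trisubstituted enolate is protonated kinetically (2,6-di-tert-butylphenol, −78 °C). The proton should enter from the same face that the iodide preferred, which inverts C6 and gives 11.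

Further compounds

F1 | step 11 | (3S,4S,5R)-8-[(tert-butyldimethylsilyl)oxy]-5-{3-[(tert-butyldimethylsilyl)oxy]propyl}-4-formyl-3-hydroxy-3,4-dimethyloct-6-ynal | O=CC[C@](C)(O)[C@@](C)(C=O)[C@@H](C#CCO[Si](C)(C)C(C)(C)C)CCCO[Si](C)(C)C(C)(C)C
F2 | step 11 | (2S,3R)-6-[(tert-butyldimethylsilyl)oxy]-3-{3-[(tert-butyldimethylsilyl)oxy]propyl}-2-[(2S)-2-hydroxypent-4-en-2-yl]-2-methylhex-4-ynal | C=CC[C@](C)(O)[C@@](C)(C=O)[C@@H](C#CCO[Si](C)(C)C(C)(C)C)CCCO[Si](C)(C)C(C)(C)C
F3 | step 11 | (1S,2S,6R)-2-hydroxy-1,2-dimethyl-5-{3-[(tert-butyldimethylsilyl)oxy]prop-1-en-2-yl}-6-{3-[(tert-butyldimethylsilyl)oxy]propyl}cyclohex-4-ene-1-carbaldehyde | C=C(CO[Si](C)(C)C(C)(C)C)C1=CC[C@](C)(O)[C@@](C)(C=O)[C@@H]1CCCO[Si](C)(C)C(C)(C)C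
F4 | step 12 | methyl (4R)-7-[(tert-butyldimethylsilyl)oxy]-4-[(1S,5S)-5-hydroxy-1,5-dimethylcyclopent-2-en-1-yl]hept-2-ynoate | COC(=O)C#C[C@@H](CCCO[Si](C)(C)C(C)(C)C)[C@]1(C)C=CC[C@]1(C)O
F5 | step 12 | methyl 2-[(4S,5S,6R)-5-ethenyl-4-hydroxy-4,5-dimethyl-6-{3-[(tert-butyldimethylsilyl)oxy]propyl}cyclohex-1-en-1-yl]prop-2-enoate | C=C(C(=O)OC)C1=CC[C@](C)(O)[C@@](C)(C=C)[C@@H]1CCCO[Si](C)(C)C(C)(C)C
F6 | step 12 | methyl (2Z)-2-[(2R,3S,4S)-3-ethenyl-4-hydroxy-3,4-dimethyl-2-{3-[(tert-butyldimethylsilyl)oxy]propyl}cyclohexylidene]propanoate | C/C(C(=O)OC)=C1\CC[C@](C)(O)[C@@](C)(C=C)[C@@H]1CCCO[Si](C)(C)C(C)(C)C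
F7 | step 12 | (1S,2S,3R,4Z)-2-ethenyl-4-(1-hydroxypropan-2-ylidene)-1,2-dimethyl-3-{3-[(tert-butyldimethylsilyl)oxy]propyl}cyclohexan-1-ol | C/C(CO)=C1\CC[C@](C)(O)[C@@](C)(C=C)[C@@H]1CCCO[Si](C)(C)C(C)(C)C
F8 | step 7 | (3R,3aS,6aS)-3-{3-[(tert-butyldimethylsilyl)oxy]propyl}-3a,6a-dimethyl-3,3a,6,6a-tetrahydro-2H-cyclopenta[b]furan-2-one | O=C1[C@H](CCCO[Si](C)(C)C(C)(C)C)[C@]2(C)C=CC[C@]2(C)O1
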